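Its constants are assumed; the flask was simulated.

Count what is left of the J, not what is made of it.

J 17 mM; G 0.51 mol%; D 66 µM; time 4.0 d

    J + G ⇌ E + G, rate k1*[J]*[G] forward; the back reaction follows from the equilibrium constant (K1 = 16.2, k1 = 16400 /M/h)
    E ⇌ L (K2 = 1.2, k2 = 0.585 /h)
    L ⇌ J (k3 = 7.34 /h)
    G + D → G.D (k4 = 8.66 × 10⁵ /M/h)

- the reaction counts as stopped when no species that holds the J changes by six tenths of a point or more over the second half of the time
- run time (flask): 4.0 d

* why nothing more happens at 4.0 d, or that something still does (it is still moving / all of J has reacted / forward and back rates have come level / no working catalyst is left)
* part of the J gone at 4.0 d
* the E standing at 4.0 d, as a percentage of the J charged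
* the L standing at 4.0 d, as a percentage of the J charged

Start at the top of the bracket. With step 1 by itself, J stops against E at one part to 16.2, so 5.81% of the charge stays J once that step has come level. That is your high end, and L has not been counted yet.

Now count L. It stands at 1.2 parts to one of E, so at 19.4 to one of J, and the constant of step 3 is the inverse of the other two, so the ring closes on one balance. This gives the balance share, the part of the charged J still free once every step has come level (thermodynamic control): 2.73%. The flask starts with its charge as J, above this share, and you take the share as your low end.

Which end applies is a question of time. E and L relax into each other by step 2 with a half-life of 0.646 h, far shorter than the 4.0 d of the run, which makes about 149 half-lives. Step 2 takes no G, so D, which binds G, leaves that clock alone. The bracket shuts on its low end. You commit to 97.3% of the J gone, E at 44.2% and L at 53.1%.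

The forecast says forward and back rates have come level, with 97.27% gone, E at 44.21% and L at 53.06%. Its J left, 2.73%, lies on the low end of the bracket, and its ground is this: “The cycle is thermodynamically consistent, so the system reaches true equilibrium”.

The flask gives forward and back rates have come level, with 97.3% of the J gone, E at 44.2% and L at 53.1%. J stands at 2.73% after 0.400 d and still at 2.73% after 40.0 d. The balance share holds no concentration; on the neighbour flask with 42 mM of J it gives 1.15 mM of free J. That neighbour flask ends with 2.73% of its charge as J.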